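(The numbers are invented; no experiment stands behind them.)

In a one-step world a flask needs a rate constant and a clock; this flask needs an end state first.

    solid substrate ⇌ dissolved substrate, rate k1*(cs1 - [dissolved substrate]) while solid is left; crystals form when [dissolved substrate] > cs1 (cs1 = 0.083 M, k1 = 0.0543 min⁻¹)
    dissolved substrate + reagent ⇌ target (K2 = 28 L mol⁻¹, k2 = 63.6 L mol⁻¹ min⁻¹)
    crystals ⇌ target, rate k3*(cs3 - [target]) while solid is left; crystals form when [target] > cs3 (cs3 = 0.098 M, k3 = 0.918 min⁻¹)
    reagent → decomposition product (k4 = 3.79 × 10⁻⁴ min⁻¹)

solid substrate 0.20 M; reagent 0.140 M; time 25 min

- amounts and yields of target count crystals too
- given per volume of solution although it is solid: solid substrate, crystals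
- at the start none of the solid substrate is in solution
- run time (flask): 25 min

* how much target and crystals together there is at 25 min, in percent of the solid substrate charged
* the change that raises the amount of target and crystals together at 25 min, in percent of the solid substrate charged most ("none" if none brings more than 2 percentage points) (eta / zeta / delta / beta / none)
* amount of target and crystals together at 25 min, in percent of the solid substrate charged, after delta

- eta: doubling the solubility in step 3, all else as stated
- zeta: doubling the dissolution coefficient of step 1, all else as stated
- delta: doubling the dissolution coefficient of step 3, all else as stated
- beta: doubling the solubility in step 1, all else as stated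

Where does this flask stop? While solid substrate remains, the solution ends at its solubility, 0.083 M. Let K be the equilibrium constant of the reaction with reagent, and c that solubility. Target in equilibrium with a saturated solution is then the reagent charge times Kc/(1+Kc). That gives 0.09788 M, or 48.9 % of the solid substrate charged. Call this the saturated ceiling.

Is there enough solid? Ceiling plus saturated solution take 0.181 M, less than the 0.20 M charged.

Will crystals form? Target comes to about 0.098 M, its solubility, only at the ceiling. So I expect none, and I expect nothing from delta or eta.

How far does this flask get by 25 min? Into an empty solution, dissolving delivers 0.113 M, which is 56.3 % of the charge. That is 62.3 % of what the end state takes. Taking target in proportion, I commit to 30.5 %.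

Where is that weak? The solution is not empty, so delivery runs lower. But early on, target takes a larger share of what dissolves: the ratio of target to dissolved substrate is 3.9 at the start and 1.18 at the ceiling. These errors pull opposite ways, so my figure stays rough.

Which change wins? Zeta speeds delivery. Beta speeds it too. With dissolved substrate at half of 0.083 M, beta dissolves at 0.00676 M min⁻¹, against 0.00451 M min⁻¹ for zeta. I choose beta.

The forecast says 31.5 %, beta, and 31.5 % after delta, slightly above my figure, on the ground that “Dissolution then limits the rate”.

The simulation gives 31.6 %, with beta best at 16 percentage points against 11 points for zeta, and 31.6 % after delta.

This flask reads below its ceiling, and two things act together. Without the undoing of target, the reading rises from 31.6 % to 54.6 %, past the ceiling; read at 250 min, it is 47.3 %, still under the ceiling.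

In the neighbour flask with 0.035 M of reagent, the ceiling falls to 12.2 %. The 0.113 M into an empty solution is a bound, not this neighbour's delivery, and it barely passes the 0.107 M its end state takes. So I do not expect the end state by 25 min. A half-saturated solution there gives 9.41 % and takes 0.0603 M, well under that bound. So I expect a reading between 9.41 % and the ceiling. The computed neighbour reads 10.4 %.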